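Count what is missing.

| flask | J | L | remark | time |
|---|---|---|---|---|
| dawn | 1 mM (fed, over 25 s) | 2 equiv | run made earlier |  |
| autumn | 1 mM (fed, over 25 s) | 4.5 equiv | run made earlier |  |
| winter | 2 mM (fed, over 25 s) | 3 equiv | run made earlier |  |
| flask | 1.0 mM (fed, over 25 s) | 3.00 equiv |  | 30 min |

| run | time / min | J / % | E / % | G / % |
|---|---|---|---|---|
| dawn | 4.00 | 0 | 68.0 | 0 |
| dawn | 8.00 | 0 | 71.1 | 0 |
| dawn | 12.0 | 0.1 | 71.4 | 0.1 |
| dawn | 15.0 | 0 | 71.4 | 0 |
| dawn | 20.0 | 0.8 | 71.2 | 0 |
| dawn | 25.0 | 0 | 72.7 | 0 |
| autumn | 2.00 | 0.5 | 72.2 | 0.2 |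
| autumn | 3.00 | 0 | 71.5 | 0.3 |
| autumn | 5.00 | 0 | 73.1 | 0 |
| autumn | 8.00 | 0.7 | 73.1 | 0 |
| autumn | 15.0 | 0 | 74.2 | 0.1 |
| autumn | 25.0 | 0.6 | 72.6 | 0.7 |
| winter | 2.00 | 0.9 | 72.6 | 0.6 |
| winter | 6.00 | 0 | 73.4 | 0 |
| winter | 12.0 | 0.2 | 73.0 | 0.4 |
| winter | 15.0 | 0.2 | 72.4 | 0.4 |
| winter | 25.0 | 0.5 | 72.5 | 0 |

(each reading ± 0.5 percentage points)

* the state of affairs at 30 min: stopped, and by what, or still going (L has run out first / it is still moving / all of J has reacted / forward and back rates have come level)
* conversion of J at 30 min
* amount of E at 30 min, in percent of the J charged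

- the numbers in the tables scatter with a standard deviation of 0.5 percentage points
- the reaction counts as stopped when no species that holds the J changes by six tenths of a point or more over the second half of the time

In each run J and G read zero within the scatter once the first minutes have passed, yet E levels off well short of the charge. So a part m, the percent found as neither J, G nor E, has gone an unseen way.

Suppose E and m both form from G with one L: dE/dt = a[G][L] and dm/dt = b[G][L], where a and b are rate constants. Dividing removes [G] and [L], and integrating from the empty start gives E/m = a/b at each moment, however L falls. This ratio is a selectivity factor, ρ, so one plateau per run is enough to read it.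

The plateau means are 71.6% for dawn from 8.00 min, 72.8% for autumn and 72.8% for winter. Dawn lies lower by 1.2 percentage points, against a scatter of 0.5 points on one reading.

The weak link is m itself, which would count stalled material as well as lost material. Dawn's 2 equiv of L is just two L per J, the amount E takes, so its m may hold stalled material, and dawn is set aside. Autumn and winter differ in both L and J yet stand level, as the supposition requires. Their mean, 72.8%, gives ρ, the E formed per unit of m, as 2.67.

The flask has winter's 3.00 equiv of L, so it should reach full conversion with J gone first. Its share of E is ρ over one plus ρ, 72.8%.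

The forecast, slightly lower, says all of J has reacted, 100% and 72.5%: “Its share hardly changes with L excess or concentration”.

The flask gives all of J has reacted, 100% conversion and 73.1% of E.

    J + L → G (k = 467 /M/s)
    J + L → Z (k = 19.9 /M/s)
    L + G → E (k = 982 /M/s)
    L + Z → E (k = 183 /M/s)
    G ⇌ X (K = 19.0, k = 0.186 /s)
    L + G → D (k = 383 /M/s)
    L ⇌ Q (K = 0.0740, k = 0.261 /s)

At 0.226 min the flask uses G 2.6 times as fast on the path to E as on the path to D, against the ρ of 2.67 read from the plateaus. At 30 min the flask holds 73.1% of E and 26.9% of D, a ratio of 2.72. A neighbour flask charged with 1.80 equiv of L ends with L at 0% of its own charge and 16.0% of the J charged held as X, and its 59.3% of E against 21.9% of D is a ratio of 2.71.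

All runs come from a simulation on assumed constants, noise included.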